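In the closed theta flask, which is the flask asked about followed so far, each G charged is still free, sits in X, or has gone elsewhere. I take one G per X, and that count is what to watch when repeating the run.

| setting | theta | zeta | flask |
|---|---|---|---|
| D | 0.020 M | 0.020 M | 0.020 M |
| G | 0.020 M | 0.013 M | 0.0200 M |
| temperature | 35 °C | 30 °C | 35 °C |
| remark | the very flask that is asked about, followed so far | run made earlier |  |
| time |  |  | 8.0 d |

| theta: time / d | theta: X / % | zeta: time / d | zeta: X / % |
|---|---|---|---|
| 0.625 | 9.2 | 0.500 | 4.2 |
| 1.67 | 22.3 | 1.04 | 7.7 |
| 3.00 | 32.7 | 1.67 | 12.2 |
| 5.00 | 37.7 | 2.08 | 15.4 |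
| 6.00 | 39.4 | 2.50 | 18.0 |

(standard deviation of a reading: 0.5 percentage points)

- autumn: at 8.0 d take out 90% of the X then present, then wait 15 d
- dusk: at 8.0 d raise the temperature by 15 K, then wait 15 d
- dawn: change nothing and wait 15 d more
- spring: at 8.0 d add G, 50.0% of the amount charged, then wait 15 d

* X, in percent of the D first charged, at 8.0 d
* what to do for the largest gain in X; "none" if nothing gains more than 2 percentage points (autumn / dusk / dawn / spring / none)
* X present, with what was taken out counted in, in percent of the D first charged, after dusk
* X present, with what was taken out counted in, in percent of the D first charged, after dawn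

- D is a solid; its amount is given per volume of the solution
- what is taken out of X is counted as made
- the numbers in the tables scatter with a standard deviation of 0.5 percentage points
- at the start none of D is in solution
- additions bring no volume worth counting

First question: does the theta rate follow D or [G]? Its first slope is 8.66 times its last, as a rough reading, while D has given 39.4% as X. In zeta, the first slope is 1.20 times the late one. At the last theta reading 60.6% of D is not in X, so I try [G] first: my working assumption is that the theta rate goes with [G].

Second question: can X by itself account for the fall? At one G per X, theta would still have 60.6% of its G free. That is a fall in [G] by a factor of 1.65, less than the fall in rate. So, if that assumption holds, G also leaves by a second path.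

The quantity to carry is the capture share, the X made per G charged, read as 39.4% at the last theta reading.

Third question: what pays at 8.0 d? The last theta step gained 1.7 percentage points in 1.00 d, so I expect waiting to add little. Added G, split by the capture share, should give 20 points, more than the margin. I choose spring.

The forecast gives 41.3% for now, 42.5% after dusk and 42.5% after dawn, and it picks spring: “Spring is therefore the safest choice.”

The flask gives 39.7%, with dawn ending at 40.0% and dusk at 39.9%.

    G → J (k = 4.16 × 10⁻⁶ s⁻¹, Ea = 95.0 kJ mol⁻¹)
    D ⇌ Z, rate k2*(cs2 - [Z]) while solid is left; crystals form when [Z] > cs2 (solubility = 1.60 mM, k = 5.97 × 10⁻⁵ s⁻¹)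
    Z + G → X (k = 0.00263 M⁻¹ s⁻¹, Ea = 79.0 kJ mol⁻¹)
    D → Q (k = 1.59 × 10⁻⁷ s⁻¹, Ea = 106 kJ mol⁻¹)
    (constants at 35 °C)

Spring gains the most, 23 points, against the 20 points from the capture share. G is the limiting reagent in this flask: at 8.00 d, free G stands at 0.468% of its charge, while 45.8% of D is still solid. For the neighbour charged with 0.050 M of G, the capture share gives 98.5% of X, and that neighbour holds 81.6%.

The runs come from a simulation from invented constants; noise was put on by code.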